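The route rests on cutting ring B, the 3-methylenecyclohexene C5–C6=C7–C8(=C17)–C9–C10 that lies between the two ring-fusion carbons, along C5–C10 and C8–C9. That ring is the retron of a [4+2] between a vinylallene (C5=C6–C7=C8=C17) and an enal (C9=C10) held together by the C1–C4 tether. One Lewis-acid-catalysed intramolecular Diels–Alder reaction therefore closes rings A and B, sets C5, C9 and C10 against a preset quaternary C4 and leaves the 6,8(17)-diene in place. Its precursor is an open-chain (2E,8E)-trienal with the silyl-protected C18 arm on C4; the C12–C16 enoate is attached to C11 afterwards.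

Key step: step 11

Assumption (remark on the chemistry): the lipase of step 3 is taken to acetylate the hydroxymethyl arm drawn for 6, and the (S)-oxazaborolidinium of step 11 is taken to be the antipode matched to the bias from C4; both are checked (Mosher ester of 8; one trial each with the (R)-catalyst and with Me2AlCl), and the enzyme mode (acetylation of the diol or hydrolysis of its diacetate) or the catalyst antipode is chosen accordingly.

Step 1
Reactants: 1 diethyl methylmalonate; 2 5-chloropent-1-yne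
Product: 4 diethyl 2-methyl-2-(pent-4-yn-1-yl)propanedioate, via malonate sodium enolate 3 (not isolated)
Conditions: NaH, THF/DMF, 0 °C; then 2, NaI (cat.), 60 °C
Reagents that add atoms: none
Why: Malonic ester alkylation, in which the soft enolate displaces halide (iodide-assisted) from the unhindered primary carbon while the far less acidic alkyne C–H stays untouched, should assemble C4 with C19, both future CH2O arms and the C3–C1–C10–C9 chain.

Step 2
Reactants: 4 diethyl 2-methyl-2-(pent-4-yn-1-yl)propanedioate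
Product: 5 2-methyl-2-(pent-4-yn-1-yl)propane-1,3-diol
Conditions: LiAlH4, THF, 0 °C → rt; H2O, aq. NaOH, H2O
Reagents that add atoms: none
Why: Hydride reduction of both esters should give the prochiral 1,3-diol, the terminal alkyne being inert to LiAlH4 apart from reversible deprotonation.

Step 3
Reactants: 5 2-methyl-2-(pent-4-yn-1-yl)propane-1,3-diol
Product: 6 (R)-2-(hydroxymethyl)-2-methylhept-6-yn-1-yl acetate
Conditions: Burkholderia cepacia lipase (lipase PS), vinyl acetate, i-Pr2O, 0–25 °C
Reagents that add atoms: vinyl acetate, CC(=O)OC=C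
Why: Lipase-catalysed desymmetrising transesterification with an irreversible acyl donor should acetylate one of the two enantiotopic hydroxymethyl groups, so the quaternary C4 stereocentre is created under enzyme control by discrimination between the methyl and pentynyl substituents.

Step 4
Reactants: 6 (R)-2-(hydroxymethyl)-2-methylhept-6-yn-1-yl acetate
Product: 7 (S)-2-{[tert-butyl(diphenyl)silyl]oxymethyl}-2-methylhept-6-yn-1-yl acetate
Conditions: TBDPSCl, imidazole, CH2Cl2, 0 °C
Reagents that add atoms: tert-butyl(chloro)diphenylsilane (TBDPSCl), CC(C)(C)[Si](Cl)(c1ccccc1)c1ccccc1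
Why: Standard silylation of the free primary alcohol (the future C18 oxygen) under mild base at low temperature should outrun 1,3-acetyl migration, the only pathway that could erode the configuration at C4.

Step 5
Reactants: 7 (S)-2-{[tert-butyl(diphenyl)silyl]oxymethyl}-2-methylhept-6-yn-1-yl acetate
Product: 8 (S)-2-{[tert-butyl(diphenyl)silyl]oxymethyl}-2-methylhept-6-yn-1-ol
Conditions: K2CO3 (cat.), MeOH, 0 °C
Reagents that add atoms: none
Why: Zemplén-type methanolysis should remove the acetate and free the arm that becomes C5, the bulky TBDPS ether being stable to carbonate and slow to migrate at 0 °C.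

Step 6
Reactants: 8 (S)-2-{[tert-butyl(diphenyl)silyl]oxymethyl}-2-methylhept-6-yn-1-ol
Product: 9 (R)-2-{[tert-butyl(diphenyl)silyl]oxymethyl}-2-methylhept-6-ynal
Conditions: Dess–Martin periodinane, NaHCO3, CH2Cl2, 0 °C → rt
Reagents that add atoms: none
Why: Dess–Martin oxidation of the neopentyl-type primary alcohol should give an aldehyde that cannot epimerise because its α-carbon is quaternary.

Step 7
Reactants: 9 (R)-2-{[tert-butyl(diphenyl)silyl]oxymethyl}-2-methylhept-6-ynal
Product: 10 tert-butyl{[(2S)-2-[(E)-2-iodoethenyl]-2-methylhept-6-yn-1-yl]oxy}diphenylsilane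
Conditions: CrCl2, CHI3, THF/1,4-dioxane, 0 °C → rt
Reagents that add atoms: iodoform, IC(I)I
Why: Takai iodo-olefination, in which the gem-dichromium species formed from iodoform and divalent chromium adds to the aldehyde and eliminates anti, should give the (E)-vinyl iodide (C6 from iodoform) and tolerates the terminal alkyne and the silyl ether.

Step 8
Reactants: 10 tert-butyl{[(2S)-2-[(E)-2-iodoethenyl]-2-methylhept-6-yn-1-yl]oxy}diphenylsilane
Product: 12 (2E,7S,8E)-7-{[tert-butyl(diphenyl)silyl]oxymethyl}-9-iodo-3,7-dimethylnona-2,8-dien-1-ol, via alkenyldimethylalane 11 (not isolated)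
Conditions: Me3Al, Cp2ZrCl2 (cat.), CH2Cl2, 0 °C → rt; then (CH2O)n, 0 °C → rt; aq. KNaC4H4O6 (tartrate)
Reagents that add atoms: trimethylaluminium, C[Al](C)C; paraformaldehyde (as formaldehyde), C=O
Why: Negishi zirconium-catalysed carboalumination adds methyl and aluminium syn across the terminal alkyne with aluminium at the terminus, and direct trapping of the alkenylalane with formaldehyde (no butyllithium ate complex, which would exchange with the vinyl iodide) should give the (E)-trisubstituted allylic alcohol carrying C20 and C11.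

Step 9
Reactants: 12 (2E,7S,8E)-7-{[tert-butyl(diphenyl)silyl]oxymethyl}-9-iodo-3,7-dimethylnona-2,8-dien-1-ol; 13 tributyl(propa-1,2-dien-1-yl)stannane (allenyltributylstannane)
Product: 14 (2E,7S,8E)-7-{[tert-butyl(diphenyl)silyl]oxymethyl}-3,7-dimethyldodeca-2,8,10,11-tetraen-1-ol
Conditions: Pd2(dba)3 (cat.), P(2-furyl)3, CuI (cat.), DMF, rt → 40 °C
Reagents that add atoms: none
Why: Stille coupling (oxidative addition of the vinyl iodide to zerovalent palladium with retention, copper-assisted allenyl transfer from tin, reductive elimination) should give the (E)-vinylallene C5=C6–C7=C8=C17 without touching the free allylic alcohol.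

Step 10
Reactants: 14 (2E,7S,8E)-7-{[tert-butyl(diphenyl)silyl]oxymethyl}-3,7-dimethyldodeca-2,8,10,11-tetraen-1-ol
Product: 15 (2E,7S,8E)-7-{[tert-butyl(diphenyl)silyl]oxymethyl}-3,7-dimethyldodeca-2,8,10,11-tetraenal
Conditions: MnO2, CH2Cl2, 0 °C; filtered, kept cold and dilute, used at once
Reagents that add atoms: none
Why: Activated MnO2 oxidises only the allylic alcohol, with retention of the (E)-alkene geometry, and is neutral enough to leave the vinylallene intact.

Step 11
Reactants: 15 (2E,7S,8E)-7-{[tert-butyl(diphenyl)silyl]oxymethyl}-3,7-dimethyldodeca-2,8,10,11-tetraenal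
Product: 16 (1R,4aS,5S,8aR)-5-{[tert-butyl(diphenyl)silyl]oxymethyl}-5,8a-dimethyl-2-methylidene-1,2,4a,5,6,7,8,8a-octahydronaphthalene-1-carbaldehyde
Conditions: (S)-o-tolyl-CBS oxazaborolidine, Tf2NH (20 mol % each), CH2Cl2 (0.02 M), −78 → −40 °C; Et3N quench, cold filtration through silica
Reagents that add atoms: none
Why: Proposed new method: the cationic boron Lewis acid binds the formyl oxygen and lowers the enal LUMO, and the s-cis vinylallene C5=C6–C7=C8 adds across C9=C10 in a concerted, asynchronous [4+2] (C5–C10 leading, C8–C9 following) in which the orthogonal distal allene π bond takes no part and emerges as the C8=C17 methylene; the closest known reaction types are Lewis-acid- and oxazaborolidinium-catalysed intramolecular Diels–Alder reactions of (E)-trienals to trans-decalins and Diels–Alder reactions of vinylallenes that give 3-methylenecyclohexenes. Ring B closes as the six-membered cycloaddition ring and ring A as the six-membered ring spanned by the four-atom C1–C4 tether in a chair-like 1,7,9-decatriene mode. C10 and C9 are set by suprafacial addition to the (E)-enal (C20 and C11 cis), C5 by the endo-formyl, tether-exo transition state that places H5 trans to C20 (trans ring fusion), and the relation of all three to C4 by the diene face exposed when the chair tether carries CH2OTBDPS equatorial and C19 axial. The step needs endo selectivity and that facial selectivity: Lewis-acid coordination of the (E)-enal should secure the first, while the equatorial preference of the bulky silyloxymethyl arm (it avoids a 1,3-diaxial contact with the C10 methyl) gives only a modest bias that the matched chiral catalyst is meant to reinforce. The substrate is suited because the sp central allene carbon is unhindered, the quaternary C4 gives a Thorpe–Ingold push and has no hydrogen for a [1,5]-shift, and the product diene is locked s-trans and cannot react again; the risk is the congested C5–C10 bond between a neopentyl carbon and a new quaternary centre.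

Step 12
Reactants: 16 (1R,4aS,5S,8aR)-5-{[tert-butyl(diphenyl)silyl]oxymethyl}-5,8a-dimethyl-2-methylidene-1,2,4a,5,6,7,8,8a-octahydronaphthalene-1-carbaldehyde
Product: 17 [(1R,4aS,5S,8aR)-5-{[tert-butyl(diphenyl)silyl]oxymethyl}-5,8a-dimethyl-2-methylidene-1,2,4a,5,6,7,8,8a-octahydronaphthalen-1-yl]methanol
Conditions: NaBH4, MeOH/CH2Cl2, −40 → 0 °C (crude 16, at once)
Reagents that add atoms: none
Why: Immediate borohydride reduction of the β,γ-unsaturated aldehyde should fix C9 before it can epimerise or the C8 alkene can move into conjugation, and it leaves the diene and silyl ether alone.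

Step 13
Reactants: 17 [(1R,4aS,5S,8aR)-5-{[tert-butyl(diphenyl)silyl]oxymethyl}-5,8a-dimethyl-2-methylidene-1,2,4a,5,6,7,8,8a-octahydronaphthalen-1-yl]methanol
Product: 18 (1R,4aS,5S,8aR)-5-{[tert-butyl(diphenyl)silyl]oxymethyl}-1-(iodomethyl)-5,8a-dimethyl-2-methylidene-1,2,4a,5,6,7,8,8a-octahydronaphthalene
Conditions: PPh3, I2, imidazole, CH2Cl2, 0 °C → rt, dark
Reagents that add atoms: iodine, II
Why: Appel-type (Garegg–Samuelsson) iodination converts the primary alcohol into the iodide through an alkoxyphosphonium ion under near-neutral conditions that should spare the diene.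

Step 14
Reactants: 18 (1R,4aS,5S,8aR)-5-{[tert-butyl(diphenyl)silyl]oxymethyl}-1-(iodomethyl)-5,8a-dimethyl-2-methylidene-1,2,4a,5,6,7,8,8a-octahydronaphthalene; 19 methyl acetoacetate
Product: 21 methyl 5-[(1R,4aS,5S,8aS)-5-{[tert-butyl(diphenyl)silyl]oxymethyl}-5,8a-dimethyl-2-methylidene-1,2,4a,5,6,7,8,8a-octahydronaphthalen-1-yl]-3-oxopentanoate, via acetoacetate dianion 20 (not isolated)
Conditions: 19 (excess), NaH, THF, 0 °C; n-BuLi, 0 °C; then 18, THF/DMPU, 0 °C → rt; H2O
Reagents that add atoms: none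
Why: γ-Alkylation of the acetoacetate dianion occurs at the more nucleophilic terminal carbon, so SN2 displacement of the primary iodide (excess dianion to offset the β-branching) should join C11 to C12 and deliver the complete C12–C15 chain.

Step 15
Reactants: 21 methyl 5-[(1R,4aS,5S,8aS)-5-{[tert-butyl(diphenyl)silyl]oxymethyl}-5,8a-dimethyl-2-methylidene-1,2,4a,5,6,7,8,8a-octahydronaphthalen-1-yl]-3-oxopentanoate
Product: 23 methyl (2Z)-5-[(1R,4aS,5S,8aS)-5-{[tert-butyl(diphenyl)silyl]oxymethyl}-5,8a-dimethyl-2-methylidene-1,2,4a,5,6,7,8,8a-octahydronaphthalen-1-yl]-3-[(diethoxyphosphoryl)oxy]pent-2-enoate, via sodium enolate 22 (not isolated)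
Conditions: NaH, Et2O, 0 °C; then ClP(O)(OEt)2, 0 °C → rt
Reagents that add atoms: diethyl chlorophosphate, CCOP(=O)(Cl)OCC
Why: O-Phosphorylation of the chelated sodium enolate, in which the enolate oxygen and the ester carbonyl are held cis, should give the (Z)-enol phosphate.

Step 16
Reactants: 23 methyl (2Z)-5-[(1R,4aS,5S,8aS)-5-{[tert-butyl(diphenyl)silyl]oxymethyl}-5,8a-dimethyl-2-methylidene-1,2,4a,5,6,7,8,8a-octahydronaphthalen-1-yl]-3-[(diethoxyphosphoryl)oxy]pent-2-enoate
Product: 24 methyl (2E)-5-[(1R,4aS,5S,8aS)-5-{[tert-butyl(diphenyl)silyl]oxymethyl}-5,8a-dimethyl-2-methylidene-1,2,4a,5,6,7,8,8a-octahydronaphthalen-1-yl]-3-methylpent-2-enoate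
Conditions: Me2CuLi (MeLi, CuI), Et2O, −78 → −45 °C
Reagents that add atoms: lithium dimethylcuprate, [Li+].C[Cu-]C (made in the flask from methyllithium, C[Li], and CuI)
Why: Cuprate addition–elimination at the β-carbon of the enol phosphate proceeds with retention, so the methyl group (C16) takes the place of the phosphate cis to the ester and the 13E enoate should result.

Step 17
Reactants: 24 methyl (2E)-5-[(1R,4aS,5S,8aS)-5-{[tert-butyl(diphenyl)silyl]oxymethyl}-5,8a-dimethyl-2-methylidene-1,2,4a,5,6,7,8,8a-octahydronaphthalen-1-yl]-3-methylpent-2-enoate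
Product: 25 methyl (2E)-5-[(1R,4aS,5S,8aS)-5-(hydroxymethyl)-5,8a-dimethyl-2-methylidene-1,2,4a,5,6,7,8,8a-octahydronaphthalen-1-yl]-3-methylpent-2-enoate
Conditions: TBAF, THF, rt → 40 °C
Reagents that add atoms: none
Why: Fluoride cleaves the Si–O bond of the neopentyl TBDPS ether (gentle warming allows for its hindrance) without affecting the enoate or the diene.

Step 18
Reactants: 25 methyl (2E)-5-[(1R,4aS,5S,8aS)-5-(hydroxymethyl)-5,8a-dimethyl-2-methylidene-1,2,4a,5,6,7,8,8a-octahydronaphthalen-1-yl]-3-methylpent-2-enoate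
Product: 26 methyl (2E)-5-[(1R,4aS,5S,8aS)-5-(acetyloxymethyl)-5,8a-dimethyl-2-methylidene-1,2,4a,5,6,7,8,8a-octahydronaphthalen-1-yl]-3-methylpent-2-enoate (methyl 18-acetoxy-ent-labda-6,8(17),13E-trien-15-oate)
Conditions: Ac2O, pyridine, DMAP (cat.), CH2Cl2, 0 °C → rt
Reagents that add atoms: acetic anhydride, CC(=O)OC(C)=O
Why: DMAP-catalysed acylation of the primary C18 alcohol should complete the target without disturbing any stereocentre or alkene.

Compound list
1 | diethyl methylmalonate | CCOC(=O)C(C)C(=O)OCC | starting material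
2 | 5-chloropent-1-yne | C#CCCCCl | starting material
3 | sodium enolate of diethyl methylmalonate | CCOC(=O)C(C)=C([O-])OCC.[Na+] | intermediate
4 | diethyl 2-methyl-2-(pent-4-yn-1-yl)propanedioate | CCOC(=O)C(C)(CCCC#C)C(=O)OCC | intermediate
5 | 2-methyl-2-(pent-4-yn-1-yl)propane-1,3-diol | OCC(C)(CO)CCCC#C | intermediate
6 | (R)-2-(hydroxymethyl)-2-methylhept-6-yn-1-yl acetate | CC(=O)OC[C@@](C)(CO)CCCC#C | intermediate
7 | (S)-2-{[tert-butyl(diphenyl)silyl]oxymethyl}-2-methylhept-6-yn-1-yl acetate | CC(=O)OC[C@@](C)(CO[Si](c1ccccc1)(c1ccccc1)C(C)(C)C)CCCC#C | intermediate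
8 | (S)-2-{[tert-butyl(diphenyl)silyl]oxymethyl}-2-methylhept-6-yn-1-ol | OC[C@@](C)(CO[Si](c1ccccc1)(c1ccccc1)C(C)(C)C)CCCC#C | intermediate
9 | (R)-2-{[tert-butyl(diphenyl)silyl]oxymethyl}-2-methylhept-6-ynal | O=C[C@@](C)(CO[Si](c1ccccc1)(c1ccccc1)C(C)(C)C)CCCC#C | intermediate
10 | tert-butyl{[(2S)-2-[(E)-2-iodoethenyl]-2-methylhept-6-yn-1-yl]oxy}diphenylsilane | I/C=C/[C@@](C)(CO[Si](c1ccccc1)(c1ccccc1)C(C)(C)C)CCCC#C | intermediate
11 | dimethyl[(1E,6S,7E)-6-{[tert-butyl(diphenyl)silyl]oxymethyl}-8-iodo-2,6-dimethylocta-1,7-dien-1-yl]alumane | I/C=C/[C@@](C)(CO[Si](c1ccccc1)(c1ccccc1)C(C)(C)C)CCC/C(C)=C/[Al](C)C | intermediate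
12 | (2E,7S,8E)-7-{[tert-butyl(diphenyl)silyl]oxymethyl}-9-iodo-3,7-dimethylnona-2,8-dien-1-ol | I/C=C/[C@@](C)(CO[Si](c1ccccc1)(c1ccccc1)C(C)(C)C)CCC/C(C)=C/CO | intermediate
13 | tributyl(propa-1,2-dien-1-yl)stannane (allenyltributylstannane) | C=C=C[Sn](CCCC)(CCCC)CCCC | starting material
14 | (2E,7S,8E)-7-{[tert-butyl(diphenyl)silyl]oxymethyl}-3,7-dimethyldodeca-2,8,10,11-tetraen-1-ol | C=C=C/C=C/[C@@](C)(CO[Si](c1ccccc1)(c1ccccc1)C(C)(C)C)CCC/C(C)=C/CO | intermediate
15 | (2E,7S,8E)-7-{[tert-butyl(diphenyl)silyl]oxymethyl}-3,7-dimethyldodeca-2,8,10,11-tetraenal | C=C=C/C=C/[C@@](C)(CO[Si](c1ccccc1)(c1ccccc1)C(C)(C)C)CCC/C(C)=C/C=O | intermediate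
16 | (1R,4aS,5S,8aR)-5-{[tert-butyl(diphenyl)silyl]oxymethyl}-5,8a-dimethyl-2-methylidene-1,2,4a,5,6,7,8,8a-octahydronaphthalene-1-carbaldehyde | C=C1C=C[C@@H]2[C@@](C)(CO[Si](c3ccccc3)(c3ccccc3)C(C)(C)C)CCC[C@@]2(C)[C@@H]1C=O | intermediate
17 | [(1R,4aS,5S,8aR)-5-{[tert-butyl(diphenyl)silyl]oxymethyl}-5,8a-dimethyl-2-methylidene-1,2,4a,5,6,7,8,8a-octahydronaphthalen-1-yl]methanol | C=C1C=C[C@@H]2[C@@](C)(CO[Si](c3ccccc3)(c3ccccc3)C(C)(C)C)CCC[C@@]2(C)[C@@H]1CO | intermediate
18 | (1R,4aS,5S,8aR)-5-{[tert-butyl(diphenyl)silyl]oxymethyl}-1-(iodomethyl)-5,8a-dimethyl-2-methylidene-1,2,4a,5,6,7,8,8a-octahydronaphthalene | C=C1C=C[C@@H]2[C@@](C)(CO[Si](c3ccccc3)(c3ccccc3)C(C)(C)C)CCC[C@@]2(C)[C@@H]1CI | intermediate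
19 | methyl acetoacetate (methyl 3-oxobutanoate) | COC(=O)CC(C)=O | starting material
20 | sodium lithium dianion of methyl acetoacetate | C=C([O-])C=C([O-])OC.[Na+].[Li+] | intermediate
21 | methyl 5-[(1R,4aS,5S,8aS)-5-{[tert-butyl(diphenyl)silyl]oxymethyl}-5,8a-dimethyl-2-methylidene-1,2,4a,5,6,7,8,8a-octahydronaphthalen-1-yl]-3-oxopentanoate | C=C1C=C[C@@H]2[C@@](C)(CO[Si](c3ccccc3)(c3ccccc3)C(C)(C)C)CCC[C@@]2(C)[C@@H]1CCC(=O)CC(=O)OC | intermediate
22 | sodium (Z)-enolate of 21 | C=C1C=C[C@@H]2[C@@](C)(CO[Si](c3ccccc3)(c3ccccc3)C(C)(C)C)CCC[C@@]2(C)[C@@H]1CC/C([O-])=C/C(=O)OC.[Na+] | intermediate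
23 | methyl (2Z)-5-[(1R,4aS,5S,8aS)-5-{[tert-butyl(diphenyl)silyl]oxymethyl}-5,8a-dimethyl-2-methylidene-1,2,4a,5,6,7,8,8a-octahydronaphthalen-1-yl]-3-[(diethoxyphosphoryl)oxy]pent-2-enoate | C=C1C=C[C@@H]2[C@@](C)(CO[Si](c3ccccc3)(c3ccccc3)C(C)(C)C)CCC[C@@]2(C)[C@@H]1CC/C(OP(=O)(OCC)OCC)=C/C(=O)OC | intermediate
24 | methyl (2E)-5-[(1R,4aS,5S,8aS)-5-{[tert-butyl(diphenyl)silyl]oxymethyl}-5,8a-dimethyl-2-methylidene-1,2,4a,5,6,7,8,8a-octahydronaphthalen-1-yl]-3-methylpent-2-enoate | C=C1C=C[C@@H]2[C@@](C)(CO[Si](c3ccccc3)(c3ccccc3)C(C)(C)C)CCC[C@@]2(C)[C@@H]1CC/C(C)=C/C(=O)OC | intermediate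
25 | methyl (2E)-5-[(1R,4aS,5S,8aS)-5-(hydroxymethyl)-5,8a-dimethyl-2-methylidene-1,2,4a,5,6,7,8,8a-octahydronaphthalen-1-yl]-3-methylpent-2-enoate | C=C1C=C[C@@H]2[C@@](C)(CO)CCC[C@@]2(C)[C@@H]1CC/C(C)=C/C(=O)OC | intermediate
26 | methyl (2E)-5-[(1R,4aS,5S,8aS)-5-(acetyloxymethyl)-5,8a-dimethyl-2-methylidene-1,2,4a,5,6,7,8,8a-octahydronaphthalen-1-yl]-3-methylpent-2-enoate (methyl 18-acetoxy-ent-labda-6,8(17),13E-trien-15-oate) | C=C1C=C[C@@H]2[C@@](C)(COC(C)=O)CCC[C@@]2(C)[C@@H]1CC/C(C)=C/C(=O)OC | target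

Total step count: 18. Longest linear sequence: 18 steps (1 → 26); stannane 13 and ester 19 are bought and enter at steps 9 and 14.

Steps most likely to fail

Step 11. The hindered β,β-disubstituted enal may react too slowly at the congested C5–C10 bond, the Lewis acid may oligomerise the vinylallene, or facial discrimination relative to C4 may be weak. The fallback uses known chemistry and replaces the allene by an ordinary (E,E)-diene that carries C17 as a latent methylene. It sets out from vinyl iodide 12. Stille coupling under the conditions of step 9 with (E)-tributyl[3-(phenylsulfanyl)prop-1-en-1-yl]stannane F1 (made from the known (E)-3-(tributylstannyl)prop-2-en-1-ol with PhSSPh and PBu3) gives dienyl sulfide alcohol F2. MnO2 gives trienal F3. A Me2AlCl-promoted intramolecular Diels–Alder reaction of this (E,E,E)-trienal in CH2Cl2 at low temperature, an established entry to trans-decalins through the endo-formyl transition state, gives sulfide aldehyde F4 with CH2SPh on C8. NaBH4 gives sulfide alcohol F5, and NaIO4 in aqueous MeOH gives sulfoxide F6. Thermal syn-elimination (toluene, 110 °C, CaCO3), for which H8 is the only β-hydrogen, forms the C8=C17 methylene and comes back to the route at alcohol 17.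

Step 14. SN2 displacement at the β-branched C11 iodide may be slow, and E2 elimination through the allylic H9 may compete under the strongly basic dianion. The fallback avoids the displacement altogether. It sets out from aldehyde 16, which is methylenated under non-basic conditions (Zn, CH2Br2, TiCl4, THF/CH2Cl2, 0 °C; Lombardo–Takai methylenation) to vinyl triene F7. 9-BBN hydroborates the monosubstituted vinyl group in preference to the 1,1-disubstituted conjugated diene and gives alkylborane F8. This is coupled in the same flask with methyl (E)-3-iodobut-2-enoate (B-alkyl Suzuki–Miyaura coupling: Pd(dppf)Cl2, AsPh3, Cs2CO3, DMF/THF/H2O, rt). The 13E geometry is carried over from the iodoalkene, and the sequence comes back to the route at enoate 24, bypassing 17–23.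

Step 3. The enzyme may discriminate poorly, or in the wrong sense, between a methyl and a pentynyl group at the prochiral quaternary carbon, and acyl migration may erode the ee. The fallback is a classical resolution that sets out from diol 5. Monosilylation (NaH, TBDPSCl, THF) gives racemic silyl ether alcohol F9, which is esterified with (S)-O-methylmandelic acid (DCC, DMAP, CH2Cl2). The diastereomeric esters are separated by chromatography or preparative HPLC, and their configuration is assigned from the NMR anisotropy pattern of the pair. The (S,S)-mandelate F10 is cleaved with K2CO3/MeOH and comes back to the route at alcohol 8.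

Further compounds
F1 | step 11 | (E)-tributyl[3-(phenylsulfanyl)prop-1-en-1-yl]stannane | CCCC[Sn](CCCC)(CCCC)/C=C/CSc1ccccc1
F2 | step 11 | (2E,7S,8E,10E)-7-{[tert-butyl(diphenyl)silyl]oxymethyl}-3,7-dimethyl-12-(phenylsulfanyl)dodeca-2,8,10-trien-1-ol | c1ccccc1SC/C=C/C=C/[C@@](C)(CO[Si](c2ccccc2)(c2ccccc2)C(C)(C)C)CCC/C(C)=C/CO
F3 | step 11 | (2E,7S,8E,10E)-7-{[tert-butyl(diphenyl)silyl]oxymethyl}-3,7-dimethyl-12-(phenylsulfanyl)dodeca-2,8,10-trienal | c1ccccc1SC/C=C/C=C/[C@@](C)(CO[Si](c2ccccc2)(c2ccccc2)C(C)(C)C)CCC/C(C)=C/C=O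
F4 | step 11 | (1R,2R,4aS,5S,8aR)-5-{[tert-butyl(diphenyl)silyl]oxymethyl}-5,8a-dimethyl-2-[(phenylsulfanyl)methyl]-1,2,4a,5,6,7,8,8a-octahydronaphthalene-1-carbaldehyde | c1ccccc1SC[C@@H]2C=C[C@@H]3[C@@](C)(CO[Si](c4ccccc4)(c4ccccc4)C(C)(C)C)CCC[C@@]3(C)[C@@H]2C=O
F5 | step 11 | [(1R,2R,4aS,5S,8aR)-5-{[tert-butyl(diphenyl)silyl]oxymethyl}-5,8a-dimethyl-2-[(phenylsulfanyl)methyl]-1,2,4a,5,6,7,8,8a-octahydronaphthalen-1-yl]methanol | c1ccccc1SC[C@@H]2C=C[C@@H]3[C@@](C)(CO[Si](c4ccccc4)(c4ccccc4)C(C)(C)C)CCC[C@@]3(C)[C@@H]2CO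
F6 | step 11 | sulfoxide of F5 (mixture at sulfur) | O=S(c1ccccc1)C[C@@H]2C=C[C@@H]3[C@@](C)(CO[Si](c4ccccc4)(c4ccccc4)C(C)(C)C)CCC[C@@]3(C)[C@@H]2CO
F7 | step 14 | (1R,4aS,5S,8aS)-5-{[tert-butyl(diphenyl)silyl]oxymethyl}-1-ethenyl-5,8a-dimethyl-2-methylidene-1,2,4a,5,6,7,8,8a-octahydronaphthalene | C=C1C=C[C@@H]2[C@@](C)(CO[Si](c3ccccc3)(c3ccccc3)C(C)(C)C)CCC[C@@]2(C)[C@@H]1C=C
F8 | step 14 | 9-{2-[(1R,4aS,5S,8aS)-5-{[tert-butyl(diphenyl)silyl]oxymethyl}-5,8a-dimethyl-2-methylidene-1,2,4a,5,6,7,8,8a-octahydronaphthalen-1-yl]ethyl}-9-borabicyclo[3.3.1]nonane | C=C1C=C[C@@H]2[C@@](C)(CO[Si](c3ccccc3)(c3ccccc3)C(C)(C)C)CCC[C@@]2(C)[C@@H]1CCB4C5CCCC4CCC5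
F9 | step 3 | racemic 2-{[tert-butyl(diphenyl)silyl]oxymethyl}-2-methylhept-6-yn-1-ol | OCC(C)(CO[Si](c1ccccc1)(c1ccccc1)C(C)(C)C)CCCC#C
F10 | step 3 | (2S)-2-{[tert-butyl(diphenyl)silyl]oxymethyl}-2-methylhept-6-yn-1-yl (2S)-2-methoxy-2-phenylacetate | CO[C@H](C(=O)OC[C@@](C)(CO[Si](c1ccccc1)(c1ccccc1)C(C)(C)C)CCCC#C)c1ccccc1
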